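**The leftover.** A leftover of 50.2% of the E, the mean of the readings, stood in maple, the very flask asked about, from the first reading to the last, with J beside it at 49.4%. Elm stayed just as flat, with J at 35.8%.

| flask | E | G | temperature | remark | time |
|---|---|---|---|---|---|
| maple | 0.20 M | 0.21 M | 5 °C | the very flask that is asked about, followed so far |  |
| elm | 0.40 M | 0.21 M | 11 °C | run made earlier |  |
| flask | 0.20 M | 0.210 M | 5 °C |  | 5.0 h |

- maple (time / min: J / %, E / %): 15.0: 49, 48; 25.0: 49, 51; 50.0: 50, 52; 90.0: 49, 50; 180: 50, 50
- elm (time / min: J / %, E / %): 1.33: 35, 65; 2.50: 35, 67; 4.00: 34, 63; 8.00: 38, 62; 15.0: 37, 68

(scatter of a reading: 1.5 percentage points)

- red: change nothing and wait 10 h more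
- blue: at 5.0 h take out 90% of the L then present, then wait 10 h
- amber: at 5.0 h add G, 100% of the amount charged, then wait 10 h
- teal: at 5.0 h raise the temperature by 10 K, then wait 10 h

- additions leave the volume as it is
- what was read earlier has a scatter of 1.5 percentage points, one standard deviation

* J, in percent of the E first charged, at 5.0 h
* the option that brings most further J ("none" if no option brings more than 2 percentage points) (red / blue / amber / teal / none)
* J present, in percent of the E first charged, after blue
* J present, in percent of the E first charged, after teal

**Two ends.** G was never read, so I supposed that the flat line marks the end of free G, with G as the limiting reagent. But this flask was charged with 1.05 G for each E, so on that supposition something besides the making of J had used part of the G. With G in great excess, the whole of the E should turn. With E in great excess, J should equal the G charged. I joined these ends as limits in series, adding reciprocals. For this flask the G charge over the sum of both charges is 51.2%; I call this the turned share, the fraction of the charged E that ends as J. For elm it gives 34.4%.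

**Two doubts.** A balance also gives a flat line, and since the runs differ in temperature, each could have its own constant. But the turned share uses no constant and still lands near both runs. It misses by 1.8 percentage points in this flask and 1.4 points in elm, against a scatter of 1.5 points per reading. So I took "now" from the readings, 49.4%, and kept the turned share for what they do not show.

**My reckoning.** On this reading, J stays at 49.4% after blue and after teal. Amber is a fresh start, with the E left against the new G, and the turned share gives 34 points further, so amber was my choice.

**The forecast.** It said “I read this as the equilibrium”, which differs from my reading. It gave 49.6% now, 64.3% after blue and 56% after teal, with amber best.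

**The flask.** This flask gave 49.1%, 49.1% after blue and 49.1% after teal, and amber brought 33 points further.

    E + G → J + L (k = 0.115 /M/s, Ea = 58.0 kJ/mol)
    2 G → X (k = 0.128 /M/s, Ea = 39.0 kJ/mol)
    (constants at 5 °C)

**The neighbour.** In this flask free G stood at 0% of its charge by 30.0 min, and X, at two G each, then held 53.3% of that charge. The turned share had said 51.2% for this flask. For a neighbour charged with a quarter of this flask's E and the same G, the turned share is 80.8%, and that neighbour gave J at 77.3%.

The readings are calculated from invented constants; the scatter is artificial.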